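**Plan**

- Retrosynthesis: cut the angelate C–O bond at the side-chain carbinol; trace the C3–O acetate back to a C3 acetyl group (Baeyer–Villiger); cut the C2–C3 bond to an open ortho-(aryloxymethyl)aryl diazoketone (carbenoid C–H insertion); take the diazoketone back to an allyl group (diazo transfer, Wacker, Claisen) and the O1–CH2 bond to a phenol alkylation.
- Enabling feature: in the dihydrofuran ring (O1, C2, C3, C3a, C7a) the acetate sits on the benzylic carbon C3, where an acetyl group can be exchanged for oxygen with retention. C2 is an ether CH that, in the open form, is an O–CH2 group 1,5 to C3 and activated by O1 and the adjacent acrylate alkene.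
- Forward: the benzene ring of 1-(4-hydroxyphenyl)ethanone is kept; both side arms are built in steps 1–7; the only new ring, the dihydrofuran, closes in step 8; acetate and angelate are placed in steps 9–11.
- Stereochemistry: the side-chain carbinol (S) comes from Noyori transfer hydrogenation; C2 and C3 (cis) come from the chiral dirhodium catalyst in the insertion; the C3–O bond inherits C3 by retentive migration; the Z alkene comes with angelic acid and is kept by acylation without a nucleophilic catalyst.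

Key step: step 8

Assumption: Rh2(S-PTTL)4, dirhodium tetrakis[N-phthaloyl-(S)-tert-leucinate], is taken to give the (2R,3S) sense by analogy with aryl diazoacetate insertions. If the first experiment shows the opposite sense, the mirror-image catalyst Rh2(R-PTTL)4 takes its place and nothing else changes.

Remark: locants follow 1-benzofuran numbering. C2 is R in ketone 12 and S from acetate 13 onward only because the CIP ranking at C2 changes when C3 gains oxygen; the geometry is the same.

**Route**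

Step 1
Reactants: 1 1-(4-hydroxyphenyl)ethan-1-one; 2 allyl bromide (3-bromoprop-1-ene)
Product: 3 1-[4-(prop-2-en-1-yloxy)phenyl]ethan-1-one
Conditions: K2CO3, acetone, reflux
Reagents that add atoms: none
Why: Williamson O-alkylation of the acidic para-acylphenol with a reactive allylic bromide under weak base.

Step 2
Reactants: 3 1-[4-(prop-2-en-1-yloxy)phenyl]ethan-1-one
Product: 5 1-[4-hydroxy-3-(prop-2-en-1-yl)phenyl]ethan-1-one, via 4-acetyl-6-allylcyclohexa-2,4-dienone 4 (not isolated)
Conditions: N,N-diethylaniline, 200 °C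
Reagents that add atoms: none
Why: Aromatic Claisen rearrangement; the [3,3] shift delivers the allyl group to the free ortho position and tautomerisation of the dienone restores the phenol.

Step 3
Reactants: 5 1-[4-hydroxy-3-(prop-2-en-1-yl)phenyl]ethan-1-one; 6 methyl 2-(bromomethyl)prop-2-enoate
Product: 7 methyl 2-{[4-acetyl-2-(prop-2-en-1-yl)phenoxy]methyl}prop-2-enoate
Conditions: K2CO3, acetone, 0 °C to rt
Reagents that add atoms: none
Why: Phenoxide alkylation by an activated allylic bromide; direct and allylically transposed (SN2') displacement on this symmetric 2-(methoxycarbonyl)allyl unit give the same ether.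

Step 4
Reactants: 7 methyl 2-{[4-acetyl-2-(prop-2-en-1-yl)phenoxy]methyl}prop-2-enoate
Product: 8 methyl 2-({4-[(1S)-1-hydroxyethyl]-2-(prop-2-en-1-yl)phenoxy}methyl)prop-2-enoate
Conditions: RuCl[(S,S)-TsDPEN](p-cymene) (1 mol%), HCO2H/Et3N (5:2), rt
Reagents that add atoms: none
Why: Noyori asymmetric transfer hydrogenation; the (S,S)-diamine ruthenium hydride reduces aryl methyl ketones through an outer-sphere six-membered transition state to (S)-1-arylethanols, formate makes the reduction irreversible, and the allyl and ester-conjugated alkenes should not be reduced.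

Step 5
Reactants: 8 methyl 2-({4-[(1S)-1-hydroxyethyl]-2-(prop-2-en-1-yl)phenoxy}methyl)prop-2-enoate
Product: 9 methyl 2-({4-[(1S)-1-{[tert-butyl(dimethyl)silyl]oxy}ethyl]-2-(prop-2-en-1-yl)phenoxy}methyl)prop-2-enoate
Conditions: TBSOTf, 2,6-lutidine, CH2Cl2, −78 to 0 °C
Reagents that add atoms: tert-butyldimethylsilyl trifluoromethanesulfonate (TBSOTf), CC(C)(C)[Si](C)(C)OS(=O)(=O)C(F)(F)F
Why: O-silylation of the secondary alcohol with a hindered, non-nucleophilic base that cannot add to the acrylate; the carbinol C–O bond is not touched, so (S) is kept.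

Step 6
Reactants: 9 methyl 2-({4-[(1S)-1-{[tert-butyl(dimethyl)silyl]oxy}ethyl]-2-(prop-2-en-1-yl)phenoxy}methyl)prop-2-enoate
Product: 10 methyl 2-({4-[(1S)-1-{[tert-butyl(dimethyl)silyl]oxy}ethyl]-2-(2-oxopropyl)phenoxy}methyl)prop-2-enoate
Conditions: PdCl2 (10 mol%), CuCl, O2 (1 atm), DMF/H2O (7:1), rt
Reagents that add atoms: water, O
Why: Tsuji–Wacker oxidation; Markovnikov hydroxypalladation of the terminal allyl alkene and β-hydride elimination give the methyl ketone while O2/CuCl reoxidise palladium, and the electron-poor 1,1-disubstituted acrylate alkene should be inert to divalent palladium here.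

Step 7
Reactants: 10 methyl 2-({4-[(1S)-1-{[tert-butyl(dimethyl)silyl]oxy}ethyl]-2-(2-oxopropyl)phenoxy}methyl)prop-2-enoate
Product: 11 methyl 2-({4-[(1S)-1-{[tert-butyl(dimethyl)silyl]oxy}ethyl]-2-(1-diazo-2-oxopropyl)phenoxy}methyl)prop-2-enoate
Conditions: p-ABSA, DBU, MeCN, 0 °C
Reagents that add atoms: 4-acetamidobenzenesulfonyl azide (p-ABSA), CC(=O)Nc1ccc(cc1)S(=O)(=O)N=[N+]=[N-]
Why: Regitz diazo transfer to the benzylic methylene flanked by aryl and acetyl, the most acidic C–H in 10, as is standard for 1-arylpropan-2-ones; the diazoketone is kept cold and used at once.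

Step 8
Reactants: 11 methyl 2-({4-[(1S)-1-{[tert-butyl(dimethyl)silyl]oxy}ethyl]-2-(1-diazo-2-oxopropyl)phenoxy}methyl)prop-2-enoate
Product: 12 methyl 2-{(2R,3S)-3-acetyl-5-[(1S)-1-{[tert-butyl(dimethyl)silyl]oxy}ethyl]-2,3-dihydro-1-benzofuran-2-yl}prop-2-enoate (2,3-cis)
Conditions: Rh2(S-PTTL)4 (2 mol%), toluene, −40 °C, slow addition of 11; filtration through neutral silica
Reagents that add atoms: none
Why: Extrusion of dinitrogen from 11 on the dirhodium tetracarboxylate leaves an electrophilic aryl(acetyl)carbenoid at the future C3, which takes up one C–H bond of the neighbouring O–CH2 group in a single asynchronous step with hydride-like transfer, so that the C2–C3 and C3–H bonds form together. The closest known reaction type is the enantioselective intramolecular C–H insertion of ortho-alkoxyaryl diazoacetates into the ether methylene under chiral dirhodium carboxylates, which gives cis-2,3-disubstituted 2,3-dihydrobenzofurans; here the acceptor is an acetyl group instead of an ester and the methylene carries the acrylate. The dihydrofuran ring (O1–C2–C3–C3a–C7a) closes by 1,5-insertion, the ortho tether leaving no other ring size accessible. C2 and C3 are created in the same event: the cis relation is the kinetic outcome of the insertion transition state, in which the C2 substituent turns away from the carboxylate wall, and the absolute (2R,3S) sense is imposed by the phthalimido/tert-butyl pocket of the catalyst, the remote side-chain centre having no influence. The step needs C–H insertion to outrun cyclopropanation and ylide formation; this is secured by the oxygen-activated, allylic C–H bond held in a five-membered-ring geometry and by the electron-poor 1,1-disubstituted acrylate alkene, a poor partner for an electrophilic carbenoid. Low temperature, dilution and base-free isolation are meant to keep the kinetic cis ketone from epimerising at the enolisable C3.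

Step 9
Reactants: 12 methyl 2-{(2R,3S)-3-acetyl-5-[(1S)-1-{[tert-butyl(dimethyl)silyl]oxy}ethyl]-2,3-dihydro-1-benzofuran-2-yl}prop-2-enoate
Product: 13 methyl 2-{(2S,3S)-3-acetoxy-5-[(1S)-1-{[tert-butyl(dimethyl)silyl]oxy}ethyl]-2,3-dihydro-1-benzofuran-2-yl}prop-2-enoate (2,3-cis)
Conditions: mCPBA, NaHCO3, CH2Cl2, 0 °C to rt
Reagents that add atoms: 3-chloroperoxybenzoic acid (mCPBA), OOC(=O)c1cccc(Cl)c1
Why: Baeyer–Villiger oxidation; the secondary benzylic C3 migrates in preference to methyl and with retention, so the cis relation is carried into the acetate, and the buffered peracid should not epoxidise the electron-poor acrylate.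

Step 10
Reactants: 13 methyl 2-{(2S,3S)-3-acetoxy-5-[(1S)-1-{[tert-butyl(dimethyl)silyl]oxy}ethyl]-2,3-dihydro-1-benzofuran-2-yl}prop-2-enoate
Product: 14 methyl 2-{(2S,3S)-3-acetoxy-5-[(1S)-1-hydroxyethyl]-2,3-dihydro-1-benzofuran-2-yl}prop-2-enoate
Conditions: HF·pyridine, pyridine, THF, 0 °C to rt
Reagents that add atoms: none
Why: Fluoride-driven cleavage of the silyl ether in a pyridine-buffered medium that should spare the acetate, the acrylate and the two ionisable benzylic C–O bonds.

Step 11
Reactants: 14 methyl 2-{(2S,3S)-3-acetoxy-5-[(1S)-1-hydroxyethyl]-2,3-dihydro-1-benzofuran-2-yl}prop-2-enoate; 15 angelic acid, (2Z)-2-methylbut-2-enoic acid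
Product: 17 (1S)-1-{(2S,3S)-3-acetoxy-2-[3-methoxy-3-oxoprop-1-en-2-yl]-2,3-dihydro-1-benzofuran-5-yl}ethyl (2Z)-2-methylbut-2-enoate (CNP0168827.1), via angelic 2,4,6-trichlorobenzoic anhydride 16 (not isolated)
Conditions: 15, 2,4,6-Cl3C6H2COCl, Et3N, toluene, rt; then 14, 75 °C
Reagents that add atoms: none
Why: Yamaguchi esterification; the alcohol attacks the less hindered angeloyl carbonyl of the mixed anhydride, the carbinol C–O bond is not broken so (S) is kept, and leaving out a nucleophilic acyl-transfer catalyst is meant to avoid Z-to-E isomerisation to the tiglate.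

**Compound list**

1 | 1-(4-hydroxyphenyl)ethan-1-one | CC(=O)c1ccc(O)cc1 | starting material
2 | allyl bromide (3-bromoprop-1-ene) | C=CCBr | starting material
3 | 1-[4-(prop-2-en-1-yloxy)phenyl]ethan-1-one | C=CCOc1ccc(C(C)=O)cc1 | intermediate
4 | 4-acetyl-6-(prop-2-en-1-yl)cyclohexa-2,4-dien-1-one (not isolated) | C=CCC1C=C(C(C)=O)C=CC1=O | intermediate
5 | 1-[4-hydroxy-3-(prop-2-en-1-yl)phenyl]ethan-1-one | C=CCc1cc(C(C)=O)ccc1O | intermediate
6 | methyl 2-(bromomethyl)prop-2-enoate | C=C(CBr)C(=O)OC | starting material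
7 | methyl 2-{[4-acetyl-2-(prop-2-en-1-yl)phenoxy]methyl}prop-2-enoate | C=C(C(=O)OC)COc1ccc(C(C)=O)cc1CC=C | intermediate
8 | methyl 2-({4-[(1S)-1-hydroxyethyl]-2-(prop-2-en-1-yl)phenoxy}methyl)prop-2-enoate | C=C(C(=O)OC)COc1ccc([C@H](C)O)cc1CC=C | intermediate
9 | methyl 2-({4-[(1S)-1-{[tert-butyl(dimethyl)silyl]oxy}ethyl]-2-(prop-2-en-1-yl)phenoxy}methyl)prop-2-enoate | C=C(C(=O)OC)COc1ccc([C@H](C)O[Si](C)(C)C(C)(C)C)cc1CC=C | intermediate
10 | methyl 2-({4-[(1S)-1-{[tert-butyl(dimethyl)silyl]oxy}ethyl]-2-(2-oxopropyl)phenoxy}methyl)prop-2-enoate | C=C(C(=O)OC)COc1ccc([C@H](C)O[Si](C)(C)C(C)(C)C)cc1CC(C)=O | intermediate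
11 | methyl 2-({4-[(1S)-1-{[tert-butyl(dimethyl)silyl]oxy}ethyl]-2-(1-diazo-2-oxopropyl)phenoxy}methyl)prop-2-enoate | C=C(C(=O)OC)COc1ccc([C@H](C)O[Si](C)(C)C(C)(C)C)cc1C(=[N+]=[N-])C(C)=O | intermediate
12 | methyl 2-{(2R,3S)-3-acetyl-5-[(1S)-1-{[tert-butyl(dimethyl)silyl]oxy}ethyl]-2,3-dihydro-1-benzofuran-2-yl}prop-2-enoate (2,3-cis) | C=C(C(=O)OC)[C@@H]1Oc2ccc([C@H](C)O[Si](C)(C)C(C)(C)C)cc2[C@@H]1C(C)=O | intermediate
13 | methyl 2-{(2S,3S)-3-acetoxy-5-[(1S)-1-{[tert-butyl(dimethyl)silyl]oxy}ethyl]-2,3-dihydro-1-benzofuran-2-yl}prop-2-enoate (2,3-cis) | C=C(C(=O)OC)[C@@H]1Oc2ccc([C@H](C)O[Si](C)(C)C(C)(C)C)cc2[C@@H]1OC(C)=O | intermediate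
14 | methyl 2-{(2S,3S)-3-acetoxy-5-[(1S)-1-hydroxyethyl]-2,3-dihydro-1-benzofuran-2-yl}prop-2-enoate | C=C(C(=O)OC)[C@@H]1Oc2ccc([C@H](C)O)cc2[C@@H]1OC(C)=O | intermediate
15 | angelic acid, (2Z)-2-methylbut-2-enoic acid | C/C=C(/C)C(=O)O | starting material
16 | (2Z)-2-methylbut-2-enoic 2,4,6-trichlorobenzoic anhydride (not isolated) | C/C=C(/C)C(=O)OC(=O)c1c(Cl)cc(Cl)cc1Cl | intermediate
17 | (1S)-1-{(2S,3S)-3-acetoxy-2-[3-methoxy-3-oxoprop-1-en-2-yl]-2,3-dihydro-1-benzofuran-5-yl}ethyl (2Z)-2-methylbut-2-enoate | C=C(C(=O)OC)[C@@H]1Oc2ccc([C@H](C)OC(=O)/C(C)=C\C)cc2[C@@H]1OC(C)=O | target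

**Count and risks**

Total steps: 11. Longest linear sequence: 11 steps (1 to 17).

Steps most likely to fail:

Step 8. The acetyl carbenoid is more electrophilic and less discriminating than an ester-bearing one. It may be diverted by the acrylate (attack on the alkene or carbonyl, or cycloaddition of the diazo group before dinitrogen is lost), or the catalyst pocket may discriminate the faces poorly. The fallback sets out from 9 and comes back at 12; it uses the ester class of carbenoid for which cis- and enantioselective ether insertion is established, and makes the acetyl group afterwards. Ozonolysis of the allyl alkene of 9 (O3, CH2Cl2, −78 °C; Me2S), which the electron-poor acrylate alkene should outlast, would give the arylacetaldehyde methyl 2-({4-[(1S)-1-{[tert-butyl(dimethyl)silyl]oxy}ethyl]-2-(2-oxoethyl)phenoxy}methyl)prop-2-enoate F1. Pinnick oxidation (NaClO2, NaH2PO4, 2-methylbut-2-ene, t-BuOH/H2O) would give {5-[(1S)-1-{[tert-butyl(dimethyl)silyl]oxy}ethyl]-2-{[2-(methoxycarbonyl)prop-2-en-1-yl]oxy}phenyl}acetic acid F2, and MeI/KHCO3 in DMF its methyl ester, methyl 2-({4-[(1S)-1-{[tert-butyl(dimethyl)silyl]oxy}ethyl]-2-(2-methoxy-2-oxoethyl)phenoxy}methyl)prop-2-enoate F3. Diazo transfer (p-ABSA, DBU, MeCN) would give the aryldiazoacetate methyl 2-({4-[(1S)-1-{[tert-butyl(dimethyl)silyl]oxy}ethyl]-2-(1-diazo-2-methoxy-2-oxoethyl)phenoxy}methyl)prop-2-enoate F4. Insertion with Rh2(S-PTTL)4 in toluene at −60 °C should give the cis ester methyl (2R,3S)-5-[(1S)-1-{[tert-butyl(dimethyl)silyl]oxy}ethyl]-2-[3-methoxy-3-oxoprop-1-en-2-yl]-2,3-dihydro-1-benzofuran-3-carboxylate F5. Base-free methylenation of the saturated C3 ester with the Petasis reagent Cp2TiMe2 (toluene, 65 °C), which should react more slowly with the conjugated, α-branched acrylate ester, would give the enol ether methyl 2-{(2R,3S)-5-[(1S)-1-{[tert-butyl(dimethyl)silyl]oxy}ethyl]-3-(1-methoxyethenyl)-2,3-dihydro-1-benzofuran-2-yl}prop-2-enoate F6. Hydrolysis with dilute aqueous oxalic acid in THF would then deliver ketone 12.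

Step 9. Oxygen insertion into a methyl ketone is slow. Meanwhile the cis ketone may epimerise at C3 by enolisation, or open reversibly by β-elimination of the phenoxide, so the kinetic cis relation may be lost. The fallback sets out from 12 and comes back at 13; it works in the stable trans series and sets C3 by inversion instead of retention. Equilibration of 12 (Et3N, CH2Cl2, rt) should give the trans ketone methyl 2-{(2R,3R)-3-acetyl-5-[(1S)-1-{[tert-butyl(dimethyl)silyl]oxy}ethyl]-2,3-dihydro-1-benzofuran-2-yl}prop-2-enoate F7, which has no stereochemical lability left. Baeyer–Villiger oxidation (mCPBA, NaHCO3, CH2Cl2) with retention would give the trans acetate methyl 2-{(2S,3R)-3-acetoxy-5-[(1S)-1-{[tert-butyl(dimethyl)silyl]oxy}ethyl]-2,3-dihydro-1-benzofuran-2-yl}prop-2-enoate F8. Mild methanolysis (K2CO3, MeOH, 0 °C) would give the trans alcohol methyl 2-{(2S,3R)-5-[(1S)-1-{[tert-butyl(dimethyl)silyl]oxy}ethyl]-3-hydroxy-2,3-dihydro-1-benzofuran-2-yl}prop-2-enoate F9. A Mitsunobu reaction with acetic acid (PPh3, DIAD, AcOH, THF, 0 °C) would install the acetate with inversion at C3 and arrive at 13.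

Step 11. The angeloyl unit may isomerise from Z to E during activation and acyl transfer, and heating may cause loss of acetic acid across C2–C3 to the aromatic benzofuran. The fallback sets out from 14 and comes back at 17; it builds the Z alkene on the ester instead of transferring a preformed angelate. Carbodiimide esterification of 14 with 2-[bis(2,2,2-trifluoroethoxy)phosphoryl]propanoic acid (DCC, DMAP cat., CH2Cl2, 0 °C) would give (1S)-1-{(2S,3S)-3-acetoxy-2-[3-methoxy-3-oxoprop-1-en-2-yl]-2,3-dihydro-1-benzofuran-5-yl}ethyl 2-[bis(2,2,2-trifluoroethoxy)phosphoryl]propanoate F10, a mixture at the phosphorus-bearing carbon, which does not matter. Still–Gennari olefination (KHMDS, 18-crown-6, THF, −78 °C; acetaldehyde) should give the Z-trisubstituted enoate, target 17, at a temperature where the acetate and acrylate should stay intact.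

**Further compounds**

F1 | step 8 | methyl 2-({4-[(1S)-1-{[tert-butyl(dimethyl)silyl]oxy}ethyl]-2-(2-oxoethyl)phenoxy}methyl)prop-2-enoate | C=C(C(=O)OC)COc1ccc([C@H](C)O[Si](C)(C)C(C)(C)C)cc1CC=O
F2 | step 8 | {5-[(1S)-1-{[tert-butyl(dimethyl)silyl]oxy}ethyl]-2-{[2-(methoxycarbonyl)prop-2-en-1-yl]oxy}phenyl}acetic acid | C=C(C(=O)OC)COc1ccc([C@H](C)O[Si](C)(C)C(C)(C)C)cc1CC(=O)O
F3 | step 8 | methyl 2-({4-[(1S)-1-{[tert-butyl(dimethyl)silyl]oxy}ethyl]-2-(2-methoxy-2-oxoethyl)phenoxy}methyl)prop-2-enoate | C=C(C(=O)OC)COc1ccc([C@H](C)O[Si](C)(C)C(C)(C)C)cc1CC(=O)OC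
F4 | step 8 | methyl 2-({4-[(1S)-1-{[tert-butyl(dimethyl)silyl]oxy}ethyl]-2-(1-diazo-2-methoxy-2-oxoethyl)phenoxy}methyl)prop-2-enoate | C=C(C(=O)OC)COc1ccc([C@H](C)O[Si](C)(C)C(C)(C)C)cc1C(=[N+]=[N-])C(=O)OC
F5 | step 8 | methyl (2R,3S)-5-[(1S)-1-{[tert-butyl(dimethyl)silyl]oxy}ethyl]-2-[3-methoxy-3-oxoprop-1-en-2-yl]-2,3-dihydro-1-benzofuran-3-carboxylate (2,3-cis) | C=C(C(=O)OC)[C@@H]1Oc2ccc([C@H](C)O[Si](C)(C)C(C)(C)C)cc2[C@@H]1C(=O)OC
F6 | step 8 | methyl 2-{(2R,3S)-5-[(1S)-1-{[tert-butyl(dimethyl)silyl]oxy}ethyl]-3-(1-methoxyethenyl)-2,3-dihydro-1-benzofuran-2-yl}prop-2-enoate | C=C(C(=O)OC)[C@@H]1Oc2ccc([C@H](C)O[Si](C)(C)C(C)(C)C)cc2[C@@H]1C(=C)OC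
F7 | step 9 | methyl 2-{(2R,3R)-3-acetyl-5-[(1S)-1-{[tert-butyl(dimethyl)silyl]oxy}ethyl]-2,3-dihydro-1-benzofuran-2-yl}prop-2-enoate (2,3-trans) | C=C(C(=O)OC)[C@@H]1Oc2ccc([C@H](C)O[Si](C)(C)C(C)(C)C)cc2[C@H]1C(C)=O
F8 | step 9 | methyl 2-{(2S,3R)-3-acetoxy-5-[(1S)-1-{[tert-butyl(dimethyl)silyl]oxy}ethyl]-2,3-dihydro-1-benzofuran-2-yl}prop-2-enoate (2,3-trans) | C=C(C(=O)OC)[C@@H]1Oc2ccc([C@H](C)O[Si](C)(C)C(C)(C)C)cc2[C@H]1OC(C)=O
F9 | step 9 | methyl 2-{(2S,3R)-5-[(1S)-1-{[tert-butyl(dimethyl)silyl]oxy}ethyl]-3-hydroxy-2,3-dihydro-1-benzofuran-2-yl}prop-2-enoate (2,3-trans) | C=C(C(=O)OC)[C@@H]1Oc2ccc([C@H](C)O[Si](C)(C)C(C)(C)C)cc2[C@H]1O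
F10 | step 11 | (1S)-1-{(2S,3S)-3-acetoxy-2-[3-methoxy-3-oxoprop-1-en-2-yl]-2,3-dihydro-1-benzofuran-5-yl}ethyl 2-[bis(2,2,2-trifluoroethoxy)phosphoryl]propanoate | C=C(C(=O)OC)[C@@H]1Oc2ccc([C@H](C)OC(=O)C(C)P(=O)(OCC(F)(F)F)OCC(F)(F)F)cc2[C@@H]1OC(C)=O
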